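**Plan**

1. Atom names (elemane numbering): ring C10 (quaternary; vinyl C1=C2, methyl), C9 (CH2), C8 (O-acyl), C7 (acrylic acid C11–C13), C6 (OH), C5 (bears C4(=C3H2)–C15H2OH).
2. Retrosynthesis: the C8 ester C–O bond is cut with inversion (cyclic sulfate of a cis C6/C8 diol); vinyl carbon C1 and O15 are folded back into a δ-lactone; C8–C9 and C5–C10 are then cut together (intramolecular Diels–Alder); finally C5–C6 (Barbier) and C7–C11 (Stille).
3. Enabling feature: C1 on C10 and O15 on the C5 side chain are 1,5-related, so a methacrylate ester of the C15 alcohol is a four-atom tether holding the C9=C10 dienophile against a C5=C6–C7=C8 diene whose two silyloxy groups are the C6 and C8 oxygens.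
4. Forward: the acyclic triene ester is assembled first; the cycloaddition closes the carbocycle and the lactone together; the lactone is unravelled (i-Bu2AlH, Wittig) into vinyl and CH2OH; the oxygens are then adjusted on the monocycle.
5. Stereochemistry: C10, C5 and C8 from the endo cycloaddition (cis-fused lactone); C7 by protonation next to the C6 ketone; C6 by chelation-controlled reduction; C8 finally inverted by SN2 opening of the cyclic sulfate with the side-chain carboxylate; absolute configuration by resolution of the cycloadduct on a chiral phase.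

Key step: step 8

Remark: alcohol 11 is racemic and its carbinol centre is destroyed in step 6; the cycloadduct of step 8 forms as a racemate and is resolved there, so 15 and all later compounds are single enantiomers. "Axial/equatorial" refers to the chair with the C10 vinyl group axial.

**Route**

Step 1
Reactants: 1 3-chloro-2-(chloromethyl)prop-1-ene; 2 potassium methacrylate
Product: 3 2-(chloromethyl)prop-2-en-1-yl 2-methylprop-2-enoate
Conditions: 1 (3 equiv), Bu4NI (cat.), BHT (cat.), DMF, 50 °C
Reagents that add atoms: none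
Why: SN2 alkylation of the carboxylate by one allylic chloride (ester formation); the excess of the symmetrical dichloride should hold back double substitution, and no stereocentre is formed.

Step 2
Reactants: 4 2-bromo-3,3-diethoxyprop-1-ene
Product: 6 tributyl(3,3-diethoxyprop-1-en-2-yl)stannane, via vinyllithium 5 (not isolated)
Conditions: n-BuLi, THF, −78 °C; then Bu3SnCl, −78 °C to rt
Reagents that add atoms: tributyltin chloride, CCCC[Sn](Cl)(CCCC)CCCC
Why: Bromine–lithium exchange and stannylation of the vinyllithium, the standard entry to 1,1-disubstituted vinylstannanes; no stereocentre is formed.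

Step 3
Reactants: 7 2-bromomalonaldehyde
Product: 8 (Z)-2-bromo-3-(tert-butyldimethylsilyloxy)prop-2-enal
Conditions: TBSCl, imidazole, CH2Cl2, 0 °C
Reagents that add atoms: tert-butyldimethylsilyl chloride, CC(C)(C)[Si](C)(C)Cl
Why: O-Silylation of the enol form of the 1,3-dialdehyde should give the vinylogous silyl formate with oxygen trans to the remaining formyl group (the less crowded, conjugatively favoured geometry); no stereocentre is formed.

Step 4
Reactants: 8 (Z)-2-bromo-3-(tert-butyldimethylsilyloxy)prop-2-enal; 6 tributyl(3,3-diethoxyprop-1-en-2-yl)stannane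
Product: 9 (E)-3-(tert-butyldimethylsilyloxy)-2-(3,3-diethoxyprop-1-en-2-yl)prop-2-enal
Conditions: Pd2(dba)3 (cat.), AsPh3, CuI (cat.), DMF, 40 °C
Reagents that add atoms: none
Why: Stille coupling of the α-bromoenal forms C7–C11 with retention of the enol ether geometry; AsPh3 and CuI are the usual accelerators for hindered 1,1-disubstituted stannanes.

Step 5
Reactants: 9 (E)-3-(tert-butyldimethylsilyloxy)-2-(3,3-diethoxyprop-1-en-2-yl)prop-2-enal; 3 2-(chloromethyl)prop-2-en-1-yl 2-methylprop-2-enoate
Product: 11 racemic allylic alcohol (C6 carbinol), via allylzinc chloride 10 (not isolated)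
Conditions: Zn dust, LiCl, THF, 0 °C to rt; aq NH4Cl
Reagents that add atoms: none
Why: Barbier allylation forms C5–C6 by 1,2-addition of the in situ allylzinc to the aldehyde and tolerates the methacrylate and the acetal; the new carbinol centre is racemic and is removed in step 6.

Step 6
Reactants: 11 racemic allylic alcohol
Product: 12 cross-conjugated β-silyloxy enone (C6 ketone)
Conditions: MnO2, CH2Cl2, rt
Reagents that add atoms: none
Why: MnO2 oxidation of an allylic alcohol under neutral conditions, which should spare the acid-labile γ-silyloxy allylic system and the acetal.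

Step 7
Reactants: 12 cross-conjugated β-silyloxy enone
Product: 14 (3Z,5E)-bis(silyloxy)triene methacrylate, via lithium enolate 13 (not isolated)
Conditions: LiN(SiMe3)2, THF, −78 °C; then TBSCl, DMPU, −78 to −20 °C
Reagents that add atoms: tert-butyldimethylsilyl chloride, CC(C)(C)[Si](C)(C)Cl
Why: Kinetic deprotonation at the doubly activated C5 methylene and O-silylation give the 2-silyloxydiene; the Z enolate (C4 cis to oxygen) is expected, as for ketones with a branched unsaturated acyl group, and no stereocentre is formed.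

Step 8
Reactants: 14 (3Z,5E)-bis(silyloxy)triene methacrylate
Product: 15 cis-fused bicyclic lactone (C8 silyloxy group cis to the lactone carbonyl)
Conditions: PhMe (0.01 M), BHT (cat.), 150 °C, sealed tube; then preparative SFC on amylose tris(3,5-dimethylphenylcarbamate)
Reagents that add atoms: none
Why: Concerted thermal [4+2] cycloaddition (type 1 intramolecular Diels–Alder reaction) of the C5=C6–C7=C8 bis(silyloxy)diene with the tethered methacrylate C9=C10; the closest known reaction type is the thermal cyclization of ester-tethered hexa-3,5-dienyl acrylates and of tethered 2-silyloxydienes to bicyclic δ-lactones. The carbocycle closes by the [4+2] event and the six-membered lactone closes at the same time in the fused mode, because the four-atom tether (C4, C15, O, C1) can only join C5 to C10; this also overrides the electronic preference of the diene for bonding C5 to the methylene carbon. C5 and C10 should be set as a cis ring fusion by the endo position of the tether carbonyl (Alder rule, α-methyl exo), and C8 follows from the E enol ether, whose outside silyloxy group ends cis to the lactone carbonyl. The selectivity needed is endo over exo; the exo (trans-fused) adduct would be a separable diastereomer. The triene is achiral, so both enantiomers form and the wanted one is taken from the chiral phase.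

Step 9
Reactants: 15 cis-fused bicyclic lactone
Product: 16 lactol (anomeric mixture)
Conditions: i-Bu2AlH, CH2Cl2, −78 °C; aq KNaC4H4O6
Reagents that add atoms: none
Why: Partial reduction of a δ-lactone to the lactol at low temperature; the silyl enol ether, silyl ether and acetal are inert, and the anomeric centre is of no consequence.

Step 10
Reactants: 16 lactol
Product: 17 vinyl cyclohexene with free C15 hydroxyl
Conditions: Ph3PCH3Br, KN(SiMe3)2, THF, 0 °C to 50 °C
Reagents that add atoms: methyltriphenylphosphonium bromide, C[P+](c1ccccc1)(c1ccccc1)c1ccccc1.[Br-]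
Why: Wittig methylenation of the open hydroxy-aldehyde form turns the tether carbonyl carbon into the C10 vinyl group and frees the C15 hydroxyl; the α-quaternary aldehyde cannot enolize, so C10 is safe.

Step 11
Reactants: 17 vinyl cyclohexene with free C15 hydroxyl
Product: 18 β-hydroxy ketone (C6 ketone, C8 hydroxyl)
Conditions: Bu4NF, AcOH (1:1), THF, 0 °C to 40 °C
Reagents that add atoms: none
Why: Buffered fluoride cleaves the silyl enol ether and the secondary silyl ether while leaving the acetal; C7 should be set by protonation anti to the C8 oxygen, which is also the equatorial (thermodynamic) epimer, so any equilibration next to the ketone leads to the same isomer.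

Step 12
Reactants: 18 β-hydroxy ketone
Product: 19 triol (C6 and C8 hydroxyls cis)
Conditions: Et2BOMe, NaBH4, THF/MeOH, −78 °C; MeOH co-evaporation
Reagents that add atoms: none
Why: Narasaka–Prasad reduction: boron links the C8 hydroxyl and the ketone oxygen, and hydride should add from the equatorial side (the axial face is screened by the axial C10 vinyl group), giving the axial C6 alcohol as the 1,3-syn diol.

Step 13
Reactants: 19 triol
Product: 20 C15 tert-butyldiphenylsilyl ether
Conditions: TBDPSCl, imidazole, CH2Cl2, 0 °C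
Reagents that add atoms: tert-butyl(chloro)diphenylsilane, CC(C)(C)[Si](Cl)(c1ccccc1)c1ccccc1
Why: Selective silylation of the primary allylic alcohol in the presence of two hindered axial secondary alcohols (steric differentiation).

Step 14
Reactants: 20 C15 tert-butyldiphenylsilyl ether
Product: 21 C6/C8 cyclic sulfate
Conditions: 1,1′-sulfonyldiimidazole, NaH, THF, −20 to 0 °C
Reagents that add atoms: 1,1′-sulfonyldiimidazole, O=S(=O)(n1ccnc1)n1ccnc1
Why: Cyclic sulfate formation from the syn-1,3-diaxial diol by sulfonyl transfer to the dialkoxide; this avoids the RuO4 oxidation of a cyclic sulfite, which the alkenes would not survive, and no stereocentre changes.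

Step 15
Reactants: 22 3-methylfuran-2(5H)-one
Product: 24 (Z)-4-acetoxy-2-methylbut-2-enoic acid, via potassium hydroxy carboxylate 23 (not isolated)
Conditions: KOH (1 equiv), MeOH/H2O, rt; evaporate; Ac2O, pyridine, DMAP (cat.), 0 °C; cold 1 M HCl
Reagents that add atoms: potassium hydroxide, [K+].[OH-]; acetic anhydride, CC(=O)OC(C)=O
Why: Saponification of the butenolide keeps the Z geometry of the ring, and acetylation of the salt caps the primary alcohol before acidification so that the acid cannot relactonize.

Step 16
Reactants: 21 C6/C8 cyclic sulfate; 24 (Z)-4-acetoxy-2-methylbut-2-enoic acid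
Product: 27 C8 ester having a free C6 hydroxyl and the C12 aldehyde, via cesium carboxylate 25 (not isolated), via cesium sulfate monoester 26 (not isolated)
Conditions: Cs2CO3, DMF, 50 °C; then H2SO4 (cat.), H2O, THF, rt
Reagents that add atoms: water, O
Why: SN2 opening of the cyclic sulfate by the carboxylate at the less hindered C8 (flanked by CH2, whereas C6 lies between two branched carbons) should invert C8 and place the ester equatorially; the aqueous acid then hydrolyses the sulfate monoester to the C6 alcohol with retention and unmasks the acetal as the enal.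

Step 17
Reactants: 27 C8 ester having a free C6 hydroxyl and the C12 aldehyde
Product: 28 acrylic acid (C15 silyl ether of the target)
Conditions: NaClO2, NaH2PO4, 2-methylbut-2-ene, t-BuOH/H2O, 0 °C
Reagents that add atoms: sodium chlorite, [Na+].[O-]Cl=O
Why: Pinnick oxidation of the α-substituted acrolein to the acrylic acid; the scavenger protects the other alkenes, and esters and the secondary alcohol are untouched.

Step 18
Reactants: 28 acrylic acid (C15 silyl ether of the target)
Product: 29 target acid
Conditions: Bu4NF, AcOH, THF, rt; work-up at pH 5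
Reagents that add atoms: none
Why: Buffered fluoride removes the primary silyl ether while the acetate and enoate should survive, and the acid, present as its carboxylate, should not lactonize onto the cis C6 hydroxyl.

**Compound list**

1 | 3-chloro-2-(chloromethyl)prop-1-ene | C=C(CCl)CCl | starting material
2 | potassium 2-methylprop-2-enoate (potassium methacrylate) | [K+].[O-]C(=O)C(C)=C | starting material
3 | 2-(chloromethyl)prop-2-en-1-yl 2-methylprop-2-enoate | C=C(C)C(=O)OCC(=C)CCl | intermediate
4 | 2-bromo-3,3-diethoxyprop-1-ene | C=C(Br)C(OCC)OCC | starting material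
5 | (3,3-diethoxyprop-1-en-2-yl)lithium | [Li]C(=C)C(OCC)OCC | intermediate
6 | tributyl(3,3-diethoxyprop-1-en-2-yl)stannane | CCCC[Sn](CCCC)(CCCC)C(=C)C(OCC)OCC | intermediate
7 | 2-bromopropanedial (2-bromomalonaldehyde) | O=CC(Br)C=O | starting material
8 | (Z)-2-bromo-3-[(tert-butyldimethylsilyl)oxy]prop-2-enal | CC(C)(C)[Si](C)(C)O/C=C(\Br)C=O | intermediate
9 | (E)-3-[(tert-butyldimethylsilyl)oxy]-2-(3,3-diethoxyprop-1-en-2-yl)prop-2-enal | CC(C)(C)[Si](C)(C)O/C=C(\C(=C)C(OCC)OCC)C=O | intermediate
10 | {2-[(2-methylprop-2-enoyloxy)methyl]prop-2-en-1-yl}zinc chloride | C=C(C)C(=O)OCC(=C)C[Zn]Cl | intermediate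
11 | racemic (E)-6-[(tert-butyldimethylsilyl)oxy]-5-(3,3-diethoxyprop-1-en-2-yl)-4-hydroxy-2-methylidenehex-5-en-1-yl 2-methylprop-2-enoate | CC(C)(C)[Si](C)(C)O/C=C(\C(=C)C(OCC)OCC)C(O)CC(=C)COC(=O)C(C)=C | intermediate
12 | (E)-6-[(tert-butyldimethylsilyl)oxy]-5-(3,3-diethoxyprop-1-en-2-yl)-2-methylidene-4-oxohex-5-en-1-yl 2-methylprop-2-enoate | CC(C)(C)[Si](C)(C)O/C=C(\C(=C)C(OCC)OCC)C(=O)CC(=C)COC(=O)C(C)=C | intermediate
13 | lithium (3Z,5E)-dienolate of 12 (lithium on the C6 oxygen) | CC(C)(C)[Si](C)(C)O/C=C(\C(=C)C(OCC)OCC)/C([O-])=C/C(=C)COC(=O)C(C)=C.[Li+] | intermediate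
14 | (3Z,5E)-4,6-bis[(tert-butyldimethylsilyl)oxy]-5-(3,3-diethoxyprop-1-en-2-yl)-2-methylidenehexa-3,5-dien-1-yl 2-methylprop-2-enoate | CC(C)(C)[Si](C)(C)O/C=C(\C(=C)C(OCC)OCC)/C(O[Si](C)(C)C(C)(C)C)=C/C(=C)COC(=O)C(C)=C | intermediate
15 | 5,7-bis[(tert-butyldimethylsilyl)oxy]-6-(3,3-diethoxyprop-1-en-2-yl)-8a-methyl-4-methylidene-3,4,4a,7,8,8a-hexahydro-1H-isochromen-1-one; 4a-H and 8a-methyl cis, 7-silyloxy cis to C1 (elemane: C1 carbonyl, C5 side chain and C8 oxygen on one face) | C[C@]12C[C@@H](O[Si](C)(C)C(C)(C)C)C(C(=C)C(OCC)OCC)=C(O[Si](C)(C)C(C)(C)C)[C@H]1C(=C)COC2=O | intermediate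
16 | lactol of 15 (1-hydroxy, both anomers) | C[C@]12C[C@@H](O[Si](C)(C)C(C)(C)C)C(C(=C)C(OCC)OCC)=C(O[Si](C)(C)C(C)(C)C)[C@H]1C(=C)COC2O | intermediate
17 | cyclohexene (C6=C7) with C10 vinyl and methyl, C8 OTBS, C6 OTBS enol ether, C7 3,3-diethoxyprop-1-en-2-yl and C5 C(=CH2)CH2OH; vinyl, C8 oxygen and C5 side chain all cis | C=C[C@@]1(C)C[C@@H](O[Si](C)(C)C(C)(C)C)C(C(=C)C(OCC)OCC)=C(O[Si](C)(C)C(C)(C)C)[C@H]1C(=C)CO | intermediate
18 | C6 ketone with C8 hydroxyl; C10 vinyl, C8 OH, C7 side chain and C5 side chain all cis | C=C[C@@]1(C)C[C@@H](O)[C@@H](C(=C)C(OCC)OCC)C(=O)[C@H]1C(=C)CO | intermediate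
19 | triol; C10 vinyl, C8 OH, C7 side chain, C6 OH and C5 side chain all cis | C=C[C@@]1(C)C[C@@H](O)[C@@H](C(=C)C(OCC)OCC)[C@@H](O)[C@H]1C(=C)CO | intermediate
20 | C15 tert-butyldiphenylsilyl ether of 19 | C=C[C@@]1(C)C[C@@H](O)[C@@H](C(=C)C(OCC)OCC)[C@@H](O)[C@H]1C(=C)CO[Si](c2ccccc2)(c2ccccc2)C(C)(C)C | intermediate
21 | cyclic sulfate bridging O6 and O8 of 20 | C=C[C@@]1(C)C[C@H]2OS(=O)(=O)O[C@H]([C@@H]2C(=C)C(OCC)OCC)[C@H]1C(=C)CO[Si](c3ccccc3)(c3ccccc3)C(C)(C)C | intermediate
22 | 3-methylfuran-2(5H)-one | CC1=CCOC1=O | starting material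
23 | potassium (Z)-4-hydroxy-2-methylbut-2-enoate | [K+].[O-]C(=O)/C(C)=C\CO | intermediate
24 | (Z)-4-acetoxy-2-methylbut-2-enoic acid | O=C(O)/C(C)=C\COC(C)=O | intermediate
25 | cesium (Z)-4-acetoxy-2-methylbut-2-enoate | [Cs+].[O-]C(=O)/C(C)=C\COC(C)=O | intermediate
26 | cesium C6 sulfate monoester of the C8 ester (C8 inverted, acetal intact) | C=C[C@@]1(C)C[C@H](OC(=O)/C(C)=C\COC(C)=O)[C@@H](C(=C)C(OCC)OCC)[C@@H](OS(=O)(=O)[O-])[C@H]1C(=C)CO[Si](c2ccccc2)(c2ccccc2)C(C)(C)C.[Cs+] | intermediate
27 | C8 (Z)-4-acetoxy-2-methylbut-2-enoate (trans to the C10 vinyl group) with free C6 OH, C7 C(=CH2)CHO and C15 OTBDPS | C=C[C@@]1(C)C[C@H](OC(=O)/C(C)=C\COC(C)=O)[C@@H](C(=C)C=O)[C@@H](O)[C@H]1C(=C)CO[Si](c2ccccc2)(c2ccccc2)C(C)(C)C | intermediate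
28 | C15 tert-butyldiphenylsilyl ether of the target acid | C=C[C@@]1(C)C[C@H](OC(=O)/C(C)=C\COC(C)=O)[C@@H](C(=C)C(=O)O)[C@@H](O)[C@H]1C(=C)CO[Si](c2ccccc2)(c2ccccc2)C(C)(C)C | intermediate
29 | 2-[(1S,2S,3R,4R,6S)-6-{[(2Z)-4-(acetyloxy)-2-methylbut-2-enoyl]oxy}-4-ethenyl-2-hydroxy-3-(3-hydroxyprop-1-en-2-yl)-4-methylcyclohexyl]prop-2-enoic acid | C=C[C@@]1(C)C[C@H](OC(=O)/C(C)=C\COC(C)=O)[C@@H](C(=C)C(=O)O)[C@@H](O)[C@H]1C(=C)CO | target

**Step count and risks**

Total step count: 18. Longest linear sequence: 15 steps (steps 3–14 and 16–18, from 2-bromomalonaldehyde 7).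

Steps most likely to fail:

Step 8. What may go wrong: poor endo/exo discrimination, the methyl-endo (tether-exo) transition state competing so that much of the triene ends up as the exo cycloadduct; the cycloaddition may also be slow because the ester must reach the lactone-like s-cis geometry.

Step 16. What may go wrong: elimination (E2 toward C7 or C9) or attack at C6 instead of substitution at C8. Fallback without substitution at C8: setting out from 20, the less hindered C8 hydroxyl is oxidized with TEMPO/PhI(OAc)2 to hydroxy ketone F3. Me4NBH(OAc)3 in MeCN/AcOH (Evans–Saksena reduction, hydride delivered from the axial C6 hydroxyl) should give the 1,3-anti diol, which is silyl ether F1. Acetal cleavage (PPTS in aqueous acetone) to enal F2 and esterification (EDC, DMAP) of the equatorial C8 hydroxyl with 24 return to the route at 27.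

Step 11. What may go wrong: loss of the C8 oxygen by β-elimination, or retro-aldol ring opening, once the free β-hydroxy ketone is exposed to fluoride. Fallback: the ketone is reduced before the C8 hydroxyl is freed. Setting out from 17, one equivalent of Bu4NF/AcOH at −40 °C should cleave only the silyl enol ether, giving β-silyloxy ketone F4. LiBH(s-Bu)3 (equatorial attack) gives the axial alcohol F5, and Bu4NF/AcOH at 40 °C then removes the C8 silyl ether and returns to the route at 19.

Further compounds
F1 | step 16 | C15 tert-butyldiphenylsilyl ether (the C8 epimer of 20) | C=C[C@@]1(C)C[C@H](O)[C@@H](C(=C)C(OCC)OCC)[C@@H](O)[C@H]1C(=C)CO[Si](c2ccccc2)(c2ccccc2)C(C)(C)C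
F2 | step 16 | enal diol from F1 (C7 C(=CH2)CHO) | C=C[C@@]1(C)C[C@H](O)[C@@H](C(=C)C=O)[C@@H](O)[C@H]1C(=C)CO[Si](c2ccccc2)(c2ccccc2)C(C)(C)C
F3 | step 16 | C8 ketone of 20 with axial C6 hydroxyl | C=C[C@@]1(C)CC(=O)[C@@H](C(=C)C(OCC)OCC)[C@@H](O)[C@H]1C(=C)CO[Si](c2ccccc2)(c2ccccc2)C(C)(C)C
F4 | step 11 | C8 tert-butyldimethylsilyl ether of 18 | C=C[C@@]1(C)C[C@@H](O[Si](C)(C)C(C)(C)C)[C@@H](C(=C)C(OCC)OCC)C(=O)[C@H]1C(=C)CO
F5 | step 11 | C8 tert-butyldimethylsilyl ether of 19 | C=C[C@@]1(C)C[C@@H](O[Si](C)(C)C(C)(C)C)[C@@H](C(=C)C(OCC)OCC)[C@@H](O)[C@H]1C(=C)CO
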